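The runs are simulated from invented constants; scatter was added.

In a one-step world X goes to G by one first-order step, and each portion of X halves once per half-life, whatever the portions before it did. These flasks have more steps: the catalyst Z takes up the reagent D to give L, L takes X to give J, J gives G and returns Z, and two L pair reversibly as Q. I wanted to know whether one half-life could still be counted on them.

| flask | X | D | Z | remark | time |
|---|---|---|---|---|---|
| Sunday's | 0.11 M (in portions, 4) | 0.32 M | 40 mM | run made earlier; portions every 2.5 h |  |
| Wednesday's | 0.64 M (in portions, 4) | 0.32 M | 40 mM | run made earlier; portions every 2.5 h |  |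
| autumn | 0.80 M (in portions, 4) | 0.320 M | 40 mM | the portions of X follow each other after 2.5 h, the first at the start | 10 h |
| spring | 0.12 M (in portions, 4) | 0.320 M | 40 mM | the portions of X follow each other after 2.5 h, the first at the start | 10 h |
| summer | 0.40 M (in portions, 4) | 0.320 M | 40 mM | the portions of X follow each other after 2.5 h, the first at the start | 10 h |
| dawn | 0.20 M (in portions, 4) | 0.320 M | 40 mM | the portions of X follow each other after 2.5 h, the first at the start | 10 h |

| run | time / h | G / % | X / % |
|---|---|---|---|
| Sunday's | 0.833 | 1.5 | 20.2 |
| Sunday's | 1.33 | 1.2 | 22.7 |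
| Sunday's | 2.00 | 3.0 | 20.4 |
| Sunday's | 3.00 | 5.8 | 41.9 |
| Sunday's | 4.00 | 9.9 | 36.7 |
| Sunday's | 6.00 | 21.2 | 51.7 |
| Sunday's | 10.0 | 41.7 | 53.3 |
| Wednesday's | 0.500 | 0 | 22.9 |
| Wednesday's | 1.50 | 1.9 | 20.9 |
| Wednesday's | 3.00 | 5.7 | 43.3 |
| Wednesday's | 4.00 | 8.5 | 40.1 |
| Wednesday's | 6.00 | 16.2 | 57.5 |
| Wednesday's | 8.00 | 21.1 | 76.1 |
| Wednesday's | 10.0 | 28.5 | 69.2 |

(standard deviation of a reading: 1 percentage point)

- the earlier runs were read with a standard deviation of 1 percentage point
- reactions considered so far: D + Z <-> L; X + L -> J; J -> Z + G; 2 L <-> Q

- the flasks put in order of amount of G, in percent of the X charged, best first, at 10 h (autumn / spring / summer / dawn)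
- the amount of G, in percent of the X charged of the flask you put first, at 10 h
- the amount of G, in percent of the X charged of the flask you put last, at 10 h

I read the half-life from Sunday's run, whose charge of 0.11 M lies next to spring's 0.12 M. From 6.00 h to 10.0 h G rose by 21 percentage points of the charge while X read near 52.5% of it, which gave a reading of 0.0976 h⁻¹. Its ln(2) counterpart, the working half-life of X, was 7.10 h. The same reading on Wednesday's run gave 14.3 h, twice as long at the larger charge, so I ranked the flasks by charge, the least first. Each G spends one D, and in autumn D is the limiting reagent, its charge matching 40.0% of the X.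

For spring I counted portions. At 10 h they had aged 10 h, 7.50 h, 5.00 h and 2.50 h, and averaging what each kept at my half-life left 56.4% as X. That gave me about 43.6% as G, with nothing set aside for J.

The forecast, made from the same two runs, gave the order spring > dawn > summer > autumn, with 41.3% first (range 39.5% to 43%) and 25% last (range 21.5% to 28%), saying: “Percent yield therefore falls as the charge rises”. My spring figure stood higher than its 41.3% and above its range.

The simulation gave spring > dawn > summer > autumn, with 42.1% in spring and 26.1% in autumn, so the forecast's order and both its ranges held.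

    D + Z ⇌ L (K = 0.720 M⁻¹, k = 110 M⁻¹ h⁻¹)
    X + L → J (k = 19.0 M⁻¹ h⁻¹)
    J → Z + G (k = 1.80 h⁻¹)
    2 L ⇌ Q, settled at all times (K = 69.0 M⁻¹)

In spring at 5.21 h, J had a half-life of 0.39 h by its step to Z and G, shorter than the 6.5 h of X by its step with L. At 10 h spring held 3.11% of the X charged as J and 55% as X, where my count on 7.10 h had left 56.4%. For the neighbour of spring with 0.10 M of Z, scaling by the Z charge shortens the half-life to 2.84 h and the same count leaves 27.1% as X; that flask kept 31.3% as X at 10.0 h.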